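| flask | starting material | reagent | time |
|---|---|---|---|
| north | 0.800 M | 1.60 M |  |
| north-east | 0.800 M | 2.40 M |  |
| south-east | 1.60 M | 1.60 M |  |
| west | 0.800 M | 3.30 M | 15 min |

- north run (time / min: [target] / M): 1.9: 0.2167; 3.8: 0.3174; 5.6: 0.3750; 7.5: 0.4085; 9.4: 0.4286; 11: 0.4395; 13: 0.4507; 15: 0.4594
- north-east run (time / min: [target] / M): 1.9: 0.3013; 3.8: 0.4259; 5.6: 0.4817; 7.5: 0.5120; 9.4: 0.5335; 11: 0.5404; 13: 0.5475; 15: 0.5511
- south-east run (time / min: [target] / M): 1.9: 0.3866; 3.8: 0.5493; 5.6: 0.6328; 7.5: 0.6865; 9.4: 0.7227; 11: 0.7428; 13: 0.7602; 15: 0.7701

(readings scatter by 0.002 M)

- the power of [reagent] that the first rate follows, about the charge of the north run; measure it at two percent of starting material made into target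
- the power of [starting material] that the first rate follows, about the charge of the north run; measure it at two percent of starting material made into target (one fixed amount of target, the same in the runs compared)
- target in the west run at 15 min, as a share of the starting material charged

- Overall: starting material + reagent -> target.
- Constant volume, constant temperature.
- What is held in complexes is read along with the free species.
- "The second partner" is reagent.
- An order is taken over about fifteen percent of the charge, up and down.

**Leftover reagent.** By the overall equation, the north run still held 1.14 M of reagent at 15 min, yet its target rose by just 0.00870 M over the last interval and stood at 0.4594 M from a charge of 0.800 M. So I asked what had become of the starting material not found as target.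

**First rates.** At 1.9 min, target in the north-east run over that in the north run was 1.39, for a reagent ratio of 1.50. The south-east run over the north run gave 1.78, for a starting-material ratio of 2.00. These readings lie well past the early point asked about, so the ratios lag, and I committed to first order in each partner: rate = k[starting material][reagent].

**My rule.** I supposed a rival first-order loss of starting material with constant k′. Each portion consumed then gives target with the share R/(R + c), where R is [reagent] and c = k′/k. For a whole run I put R at its mean, the value between the two ends. In the north-east run that mean was 2.12 M, and the share reached was 68.9%. This gave c = 0.959 M, the escape concentration: the reagent level at which target and loss take equal shares. It is a reading and it drifts, since the north run gives 1.02 M and the south-east run 1.31 M. I used the north-east value, from the earlier run with the most reagent per starting material.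

**West estimate.** Taking the west run as finished by 15 min, I found that its starting reagent gives a share of 77.5%, which puts its mean reagent at 2.99 M and my estimate of its share at 75.7%.

**The forecast.** It gave 0.95 in reagent, 0.9 in starting material and 77% for the west run, on a different ground from mine: “All three plateaus fit one equilibrium”.

**The result.** The simulation gave orders of 1.0 in reagent and 1.0 in starting material, and 76.5% for the west run, so the forecast stands on all three.

    starting material + reagent → target + by-product (0.1326 M⁻¹ min⁻¹)
    starting material → decomposed substrate (0.1092 min⁻¹)
    reagent + by-product ⇌ reagent-by-product salt, settled at all times (2.240 M⁻¹)

**The loss.** The west run falls short mainly through the loss of starting material to decomposed substrate, which accounts for 94% of what is missing. The escape concentration put the lost share in the west run at 24.3%, and taking that loss away raised the west run's target by 22 percentage points. With c at zero the rule gives a whole share, and the forecast's 77% would be wrong for a west run without that loss, which reached 98.6%.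

The earlier runs and the new flask come from a simulation with made-up constants; the scatter is artificial.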